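Slowness was my first question: I held each step's time against the run, then asked of each constant how far the share of Jf in dusk would move if it were off.

| setting | dusk | autumn | dawn | winter |
|---|---|---|---|---|
| Ja | 0.40 M | 0.40 M | 0.40 M (fed, over 6.00 min) | 0.40 M |
| Jb | 0.360 M | 0.360 M | 0.360 M | 0.360 M (fed, over 6.00 min) |
| Je | 0.200 M | 0.200 M | 0.200 M | 0.200 M |
| time | 6.0 min |  | 6.0 min | 6.0 min |
| remark | everything together in a closed stirred flask, run for 6.0 min | a single well-mixed tank run continuously and read at steady state, 6.0 min in it on average | a stirred flask in which Ja is dosed at a steady rate over 6.00 min without added volume, worked up at 6.0 min | a stirred flask in which Jb is dosed at a steady rate over 6.00 min without added volume, worked up at 6.0 min |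

    Ja + Jb → Jf (k1 = 0.0482 M⁻¹ s⁻¹)
    Ja → Jc (k2 = 0.00295 s⁻¹)
    Jb → Jd (k3 = 0.0292 s⁻¹)
    Jf ⇌ Jg (K4 = 1.0, k4 = 0.0213 s⁻¹)
    Ja + Je → Jh (k5 = 0.0139 M⁻¹ s⁻¹)

- the set-up with the highest share of Jf in all that became Jf or Jc or Jg, at the outlet or at the end ("none" if the first two lie within 2 percentage points) (dusk / autumn / dawn / winter / none)
- share of Jf in all that became Jf or Jc or Jg, at the outlet or at the end, dusk
- share of Jf in all that became Jf or Jc or Jg, at the outlet or at the end, autumn
- share of Jf in all that became Jf or Jc or Jg, at the outlet or at the end, dawn
- share of Jf in all that became Jf or Jc or Jg, at the outlet or at the end, winter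

- the stated concentrations are those of everything mixed, before any reaction; amounts are the same in each set-up
- the feed brings no volume worth counting
- run time (dusk): 6.0 min

In dusk the exchange of Jf with Jg relaxes with a half-life of 0.271 min, shorter than the run of 6.0 min, so an error in its rate constant moved little. Its equilibrium constant counted in full, since it leaves Jf half of the pair. At the charged [Ja], Jb lives about 0.344 min, also shorter than the run, so its two constants counted as their ratio, and that ratio I had to know well. I call it the even-split level κ, the [Ja] at which Jb goes equally to Jf and to Jd, the decay constant of Jb over the constant of its step with Ja: 0.606 M. [Ja]/κ is the selectivity factor of Jb. The constant of Ja's passing to Jc mattered nearly in proportion, with a half-life of 3.9 min set against the run, while that of Jh acted through [Ja].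

I followed the Jb left: each part that vanishes becomes Jf with share [Ja]/([Ja]+κ). In dusk the charged level gave 39.8%, or 0.143 M. That lowers [Ja], so I took the mean level 0.328 M and got 0.127 M of Jf plus Jg. The remaining 0.273 M of Ja then bled away at 0.344 min⁻¹, with [Je] held at its charge, giving 0.123 M of Jc and a dusk share of 25.4%. At the start of dawn, [Ja] gains 0.0381 M in one decay time of Jb, far below κ, so I put dawn well under dusk and went no further.

The forecast gave 22.6% for dusk, 15.9% for autumn, 5.6% for dawn and 13.8% for winter, with dusk best, holding that “Jb is lost quickly to its own decay”. For dusk it stood 2.8 percentage points below me.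

The simulation gave 22.9%, 15.9%, 5.70% and 13.6% in that order, with dusk best, inside the forecast's ranges. Dusk held 0.118 M of Jf plus Jg against my 0.127 M. The dusk share leans on the back reaction of Jg to Jf: without that step it reads 0.0386% instead of 22.9%, and the best set-up changes, so a run without that back reaction would overturn the forecast. For the neighbour of dusk with 0.61 M of Jb, κ gives 0.243 M, a mean [Ja] of 0.279 M, and 0.192 M of Jf plus Jg. The run held 0.181 M, with a share of 31.5%.

(The rate constants belong to no real substance.)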